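**Retrosynthetic overview**

1. Numbering used throughout (bicyclo[9.3.1]pentadecane): C1/C11 bridgeheads, C2–C10 the (3Z,7Z)-diene bridge, C12 the spiro-oxirane carbon, C13, C14, C15 the quaternary carbon (CHO, homoprenyl). Endgame: CHO ⇐ CH2OPMB; oxirane ⇐ C12 ketone (methylene transfer) ⇐ C13 enol triflate (1,2-carbonyl transposition).
2. Key disconnection: C1–C14 and C11–C15 together, back to the acyclic (2Z,5Z,9Z,13E)-silyloxypentaenal 21. One intramolecular Diels–Alder macrobicyclisation builds the cyclohexene and, with the same two bonds, the 12- and 14-membered rings; the oxirane is the last ring (step 17).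
3. Enabling feature: in ring C1–C15–C11–C12–C13–C14 the formyl-bearing quaternary C15 lies between both bridgeheads. C15=C1 is therefore a CHO-activated dienophile and C11=C12–C13=C14 a diene whose two ends are already joined through the C2–C10 bridge.
4. The silyloxy activator is put on C13, not on the target's oxygenated C12. Only then do the "para" (OSi) and "ortho" (C11 alkyl) preferences both demand the bridged C11–C15/C1–C14 union; the oxygen is moved to C12 afterwards.
5. 21 is assembled linearly: two propyne carbocuprations (both Z-trisubstituted alkenes), Still–Gennari olefination (Z-enoate), Wittig reaction (E-enone), silyl dienol ether formation.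

Key step: step 12

Assumption: the (3aS)-prolinol-derived oxazaborolidinium salt is taken to deliver the diene to the Re face of C2 of enal 21, as its formyl C–H···O binding model suggests for 2-substituted enals; should the sense prove opposite, the (3aR)-catalyst is used with no other change. Compounds 1, 2, 3, 12, 13 and 17 are taken as commercial.

**Route**

Step 1
Reactants: 1 2-(2-bromoethyl)-1,3-dioxolane; 2 propyne; 3 oxirane
Product: 6 (3Z)-6-(1,3-dioxolan-2-yl)-4-methylhex-3-en-1-ol, via Grignard reagent 4 (not isolated), via Z-alkenylcopper reagent 5 (not isolated)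
Conditions: Mg, THF, 25 °C; CuBr·SMe2, Et2O–Me2S, −45 °C; 2, −25 °C; LiC≡C–C3H7 (from pent-1-yne, n-BuLi), HMPA, then 3, −78 → −10 °C; aq. NH4Cl
Reagents that add atoms: none
Why: Carbocupration of a terminal alkyne is a stereospecific syn addition that puts the alkyl group on the methyl-bearing carbon and copper on the terminal carbon, so the Z-trisubstituted alkene (later C7=C8, C6 cis to C9) is fixed, and the alkenylcopper, activated as its lithium pentynyl cuprate, opens oxirane with retention (epoxide opening by an organocuprate).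

Step 2
Reactants: 6 (3Z)-6-(1,3-dioxolan-2-yl)-4-methylhex-3-en-1-ol
Product: 7 2-[(3Z)-6-bromo-3-methylhex-3-en-1-yl]-1,3-dioxolane
Conditions: CBr4, PPh3, 2,6-lutidine, CH2Cl2, 0 °C
Reagents that add atoms: tetrabromomethane, BrC(Br)(Br)Br
Why: Appel bromination converts the primary alcohol into the bromide under near-neutral conditions that leave the acetal and the Z-alkene untouched.

Step 3
Reactants: 7 2-[(3Z)-6-bromo-3-methylhex-3-en-1-yl]-1,3-dioxolane; 2 propyne; 3 oxirane
Product: 10 (3Z,7Z)-10-(1,3-dioxolan-2-yl)-4,8-dimethyldeca-3,7-dien-1-ol, via Grignard reagent 8 (not isolated), via Z-alkenylcopper reagent 9 (not isolated)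
Conditions: Mg, THF, 25 °C; CuBr·SMe2, Et2O–Me2S, −45 °C; 2, −25 °C; LiC≡C–C3H7 (from pent-1-yne, n-BuLi), HMPA, then 3, −78 → −10 °C; aq. NH4Cl
Reagents that add atoms: none
Why: A second syn-carbocupration of propyne followed by oxirane opening sets the other Z-trisubstituted alkene (later C3=C4, C2 cis to C5) by the same stereospecific mechanism, and the acetal and the first alkene are inert to the organocopper reagent.

Step 4
Reactants: 10 (3Z,7Z)-10-(1,3-dioxolan-2-yl)-4,8-dimethyldeca-3,7-dien-1-ol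
Product: 11 (3Z,7Z)-10-(1,3-dioxolan-2-yl)-4,8-dimethyldeca-3,7-dienal
Conditions: DMP, NaHCO3, CH2Cl2, 0 °C; used at once
Reagents that add atoms: none
Why: Dess–Martin oxidation under bicarbonate buffering gives the β,γ-unsaturated aldehyde without acid- or base-induced migration of the C3=C4 double bond into conjugation.

Step 5
Reactants: 12 methyl 2-[bis(2,2,2-trifluoroethoxy)phosphoryl]acetate; 13 5-bromo-2-methylpent-2-ene
Product: 14 methyl 2-[bis(2,2,2-trifluoroethoxy)phosphoryl]-6-methylhept-5-enoate (racemic)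
Conditions: NaH, DMSO, NaI (cat.), 50 °C
Reagents that add atoms: none
Why: C-Alkylation of the sodium salt of the phosphonoacetate with a primary homoallylic bromide (enolate alkylation) installs the future homoprenyl side chain, and the new stereocentre is racemic and is destroyed in step 6.

Step 6
Reactants: 11 (3Z,7Z)-10-(1,3-dioxolan-2-yl)-4,8-dimethyldeca-3,7-dienal; 14 methyl 2-[bis(2,2,2-trifluoroethoxy)phosphoryl]-6-methylhept-5-enoate
Product: 15 methyl (2Z,5Z,9Z)-12-(1,3-dioxolan-2-yl)-6,10-dimethyl-2-(4-methylpent-3-en-1-yl)dodeca-2,5,9-trienoate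
Conditions: 14, KHMDS, 18-crown-6, THF, −78 °C; then 11, −78 °C
Reagents that add atoms: none
Why: Still–Gennari olefination, in which the electron-poor bis(trifluoroethyl) phosphonate under dissociating conditions gives the Z-trisubstituted enoate kinetically, puts the ester cis to the C4 chain, the geometry that later places CHO and the C2 bridge cis on the ring.

Step 7
Reactants: 15 methyl (2Z,5Z,9Z)-12-(1,3-dioxolan-2-yl)-6,10-dimethyl-2-(4-methylpent-3-en-1-yl)dodeca-2,5,9-trienoate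
Product: 16 methyl (2Z,5Z,9Z)-6,10-dimethyl-2-(4-methylpent-3-en-1-yl)-13-oxotrideca-2,5,9-trienoate
Conditions: 1 M aq. HCl, THF, 23 °C
Reagents that add atoms: water, O
Why: Acid-catalysed acetal hydrolysis releases the aldehyde, and the methyl ester and the isolated trisubstituted alkenes are stable to dilute aqueous acid at room temperature.

Step 8
Reactants: 16 methyl (2Z,5Z,9Z)-6,10-dimethyl-2-(4-methylpent-3-en-1-yl)-13-oxotrideca-2,5,9-trienoate; 17 1-(triphenyl-λ5-phosphanylidene)propan-2-one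
Product: 18 methyl (2Z,5Z,9Z,13E)-6,10-dimethyl-2-(4-methylpent-3-en-1-yl)-15-oxohexadeca-2,5,9,13-tetraenoate
Conditions: CH2Cl2, 40 °C
Reagents that add atoms: none
Why: Wittig olefination with a stabilised acyl ylide reacts only with the aldehyde, not the ester, and gives the E-enone.

Step 9
Reactants: 18 methyl (2Z,5Z,9Z,13E)-6,10-dimethyl-2-(4-methylpent-3-en-1-yl)-15-oxohexadeca-2,5,9,13-tetraenoate
Product: 19 methyl (2Z,5Z,9Z,13E)-6,10-dimethyl-2-(4-methylpent-3-en-1-yl)-15-{[tri(propan-2-yl)silyl]oxy}hexadeca-2,5,9,13,15-pentaenoate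
Conditions: i-Pr3SiOTf, Et3N, CH2Cl2, −78 → 0 °C
Reagents that add atoms: tri(propan-2-yl)silyl trifluoromethanesulfonate, CC(C)[Si](OS(=O)(=O)C(F)(F)F)(C(C)C)C(C)C
Why: Soft enolisation of the methyl ketone (silyl triflate/amine) occurs at the methyl group and gives the cross-conjugated 2-silyloxy-1,3-diene with the E-alkene retained, while the ester is not enolised under these conditions.

Step 10
Reactants: 19 methyl (2Z,5Z,9Z,13E)-6,10-dimethyl-2-(4-methylpent-3-en-1-yl)-15-{[tri(propan-2-yl)silyl]oxy}hexadeca-2,5,9,13,15-pentaenoate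
Product: 20 (2Z,5Z,9Z,13E)-6,10-dimethyl-2-(4-methylpent-3-en-1-yl)-15-{[tri(propan-2-yl)silyl]oxy}hexadeca-2,5,9,13,15-pentaen-1-ol
Conditions: DIBAL-H, CH2Cl2, −78 °C; aq. Rochelle salt
Reagents that add atoms: none
Why: DIBAL-H reduces the enoate to the allylic alcohol (1,2-reduction) at low temperature with retention of the Z-geometry, and the bulky silyl dienol ether is inert to the hydride and to the neutral tartrate work-up.

Step 11
Reactants: 20 (2Z,5Z,9Z,13E)-6,10-dimethyl-2-(4-methylpent-3-en-1-yl)-15-{[tri(propan-2-yl)silyl]oxy}hexadeca-2,5,9,13,15-pentaen-1-ol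
Product: 21 (2Z,5Z,9Z,13E)-6,10-dimethyl-2-(4-methylpent-3-en-1-yl)-15-{[tri(propan-2-yl)silyl]oxy}hexadeca-2,5,9,13,15-pentaenal
Conditions: MnO2, CH2Cl2, 23 °C; used at once
Reagents that add atoms: none
Why: MnO2 oxidises only the allylic alcohol, under neutral heterogeneous conditions that avoid Z-to-E isomerisation of the enal and deconjugation through the doubly allylic C4 methylene and that spare the silyl dienol ether.

Step 12
Reactants: 21 (2Z,5Z,9Z,13E)-6,10-dimethyl-2-(4-methylpent-3-en-1-yl)-15-{[tri(propan-2-yl)silyl]oxy}hexadeca-2,5,9,13,15-pentaenal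
Product: 22 (1S,3Z,7Z,11S,15S)-4,8-dimethyl-15-(4-methylpent-3-en-1-yl)-13-{[tri(propan-2-yl)silyl]oxy}bicyclo[9.3.1]pentadeca-3,7,12-triene-15-carbaldehyde
Conditions: (3aS)-1-(2-methylphenyl)-3,3-diphenyltetrahydro-1H,3H-pyrrolo[1,2-c][1,3,2]oxazaborole·HNTf2 (20 mol %), CH2Cl2, −78 → −40 °C, slow addition of 21 to a final 1 mM
Reagents that add atoms: none
Why: The N-protonated oxazaborolidine binds the formyl group of 21 and lowers its LUMO, and the 2-silyloxydiene adds in a concerted, asynchronous, suprafacial [4+2] cycloaddition in which C14 (largest HOMO coefficient, next to C–OSi) bonds to the enal β-carbon C1 and the alkyl-bearing diene terminus C11 bonds to the α-carbon C15; the closest known reaction type is the catalytic enantioselective intramolecular Diels–Alder macrobicyclisation of a 2-silyloxydiene tethered to a 2-substituted enal under chiral oxazaborolidinium catalysis. The cyclohexene closes by the [4π+2π] addition itself, and the same C11–C15 bond closes the 12-membered carbocycle in the bridged (1,3 across C15) mode while C1–C14 completes the 14-membered perimeter, so no ring exists before this step. C1 and C15 take their relative configuration from the Z-geometry of the enal (the C2 tether stays cis to CHO), C11 from the E-diene reacting through the formyl-exo/homoprenyl-endo transition state that 2-substituted enals prefer (C10 trans to CHO), and the absolute configuration from the catalyst, which must expose the Re face of C15. The step needs bridged rather than fused regiochemistry, which the C13 silyloxy group and the C11 alkyl group both dictate, and ring closure in preference to oligomerisation, which slow addition at high dilution and the low-temperature catalysed pathway should secure.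

Step 13
Reactants: 22 (1S,3Z,7Z,11S,15S)-4,8-dimethyl-15-(4-methylpent-3-en-1-yl)-13-{[tri(propan-2-yl)silyl]oxy}bicyclo[9.3.1]pentadeca-3,7,12-triene-15-carbaldehyde
Product: 23 [(1S,3Z,7Z,11S,15S)-4,8-dimethyl-15-(4-methylpent-3-en-1-yl)-13-{[tri(propan-2-yl)silyl]oxy}bicyclo[9.3.1]pentadeca-3,7,12-trien-15-yl]methanol
Conditions: NaBH4, EtOH–THF, 0 °C
Reagents that add atoms: none
Why: Borohydride reduction of the non-enolisable neopentyl aldehyde masks the formyl group at the alcohol level for steps 16 and 17, in which a free aldehyde would compete, and touches no stereocentre.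

Step 14
Reactants: 23 [(1S,3Z,7Z,11S,15S)-4,8-dimethyl-15-(4-methylpent-3-en-1-yl)-13-{[tri(propan-2-yl)silyl]oxy}bicyclo[9.3.1]pentadeca-3,7,12-trien-15-yl]methanol
Product: 24 {[(1S,3Z,7Z,11S,15S)-15-{[(4-methoxyphenyl)methoxy]methyl}-4,8-dimethyl-15-(4-methylpent-3-en-1-yl)bicyclo[9.3.1]pentadeca-3,7,12-trien-13-yl]oxy}tri(propan-2-yl)silane
Conditions: NaH, 4-MeOC6H4CH2Cl, Bu4NI (cat.), THF–DMF, 0 → 23 °C
Reagents that add atoms: 1-(chloromethyl)-4-methoxybenzene, COc1ccc(CCl)cc1
Why: Williamson etherification gives a 4-methoxybenzyl ether that survives fluoride, palladium catalysis and sulfur ylides and is removed later under neutral oxidative conditions.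

Step 15
Reactants: 24 {[(1S,3Z,7Z,11S,15S)-15-{[(4-methoxyphenyl)methoxy]methyl}-4,8-dimethyl-15-(4-methylpent-3-en-1-yl)bicyclo[9.3.1]pentadeca-3,7,12-trien-13-yl]oxy}tri(propan-2-yl)silane
Product: 25 (1S,3Z,7Z,11S,15S)-15-{[(4-methoxyphenyl)methoxy]methyl}-4,8-dimethyl-15-(4-methylpent-3-en-1-yl)bicyclo[9.3.1]pentadeca-3,7,12-trien-13-yl trifluoromethanesulfonate
Conditions: CsF, PhNTf2, DME, 23 °C
Reagents that add atoms: N-phenylbis(trifluoromethanesulfonimide), O=S(=O)(N(c1ccccc1)S(=O)(=O)C(F)(F)F)C(F)(F)F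
Why: Fluoride cleaves the silyl enol ether to the caesium enolate, which is trapped on oxygen by the triflimide before it can equilibrate, so the alkenyl triflate keeps the C12=C13 regiochemistry fixed by the cycloaddition (regiospecific enol triflate formation).

Step 16
Reactants: 25 (1S,3Z,7Z,11S,15S)-15-{[(4-methoxyphenyl)methoxy]methyl}-4,8-dimethyl-15-(4-methylpent-3-en-1-yl)bicyclo[9.3.1]pentadeca-3,7,12-trien-13-yl trifluoromethanesulfonate
Product: 27 (1R,3Z,7Z,11R,15S)-15-{[(4-methoxyphenyl)methoxy]methyl}-4,8-dimethyl-15-(4-methylpent-3-en-1-yl)bicyclo[9.3.1]pentadeca-3,7-dien-12-one, via morpholine enamine 26 (not isolated)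
Conditions: Pd(OAc)2 (10 mol %), P(4-MeOC6H4)3 (25 mol %), N-methylbicyclo[2.2.1]hept-2-ene-2-carboxamide (50 mol %), morpholin-4-yl benzoate, i-PrOH, Cs2CO3, 1,4-dioxane, 100 °C; then 1 M aq. HCl, THF, 0 °C
Reagents that add atoms: morpholin-4-yl benzoate, O=C(ON1CCOCC1)c1ccccc1 (nitrogen of 26); water, O (oxygen of 27)
Why: Carbonyl 1,2-transposition by palladium/norbornene (Catellani-type) catalysis, in which zerovalent palladium inserts into the alkenyl C13–OTf bond, norbornene relays amination of the adjacent vinylic C12–H by the N–O electrophile, hydride from isopropoxide terminates at C13 and mild hydrolysis of enamine 26 (double bond C12=C13, so C11 is not epimerised) gives the C12 ketone.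

Step 17
Reactants: 27 (1R,3Z,7Z,11R,15S)-15-{[(4-methoxyphenyl)methoxy]methyl}-4,8-dimethyl-15-(4-methylpent-3-en-1-yl)bicyclo[9.3.1]pentadeca-3,7-dien-12-one
Product: 28 (1R,3Z,7Z,11R,12S,15S)-15-{[(4-methoxyphenyl)methoxy]methyl}-4,8-dimethyl-15-(4-methylpent-3-en-1-yl)spiro[bicyclo[9.3.1]pentadeca-3,7-diene-12,2'-oxirane]
Conditions: Me3S+ I−, KHMDS, THF, −10 → 0 °C
Reagents that add atoms: trimethylsulfonium iodide, C[S+](C)C.[I-]
Why: Corey–Chaykovsky epoxidation, in which the sulfonium ylide adds irreversibly to the C12 ketone and the betaine closes to the oxirane, should deliver CH2 equatorially on the chair whose axial homoprenyl group blocks the opposite face, anti to the C10 substituent on C11 and cis to the C15 oxymethyl group (12S).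

Step 18
Reactants: 28 (1R,3Z,7Z,11R,12S,15S)-15-{[(4-methoxyphenyl)methoxy]methyl}-4,8-dimethyl-15-(4-methylpent-3-en-1-yl)spiro[bicyclo[9.3.1]pentadeca-3,7-diene-12,2'-oxirane]
Product: 29 [(1R,3Z,7Z,11R,12S,15S)-4,8-dimethyl-15-(4-methylpent-3-en-1-yl)spiro[bicyclo[9.3.1]pentadeca-3,7-diene-12,2'-oxiran]-15-yl]methanol
Conditions: DDQ, CH2Cl2/pH 7 phosphate buffer, 0 °C
Reagents that add atoms: none
Why: Oxidative cleavage of the 4-methoxybenzyl ether with DDQ at buffered neutral pH releases the primary alcohol without acid, so the acid-labile spiro-oxirane and the alkenes survive.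

Step 19
Reactants: 29 [(1R,3Z,7Z,11R,12S,15S)-4,8-dimethyl-15-(4-methylpent-3-en-1-yl)spiro[bicyclo[9.3.1]pentadeca-3,7-diene-12,2'-oxiran]-15-yl]methanol
Product: 30 (1R,3Z,7Z,11R,12S,15S)-4,8-dimethyl-15-(4-methylpent-3-en-1-yl)spiro[bicyclo[9.3.1]pentadeca-3,7-diene-12,2'-oxirane]-15-carbaldehyde
Conditions: DMP, NaHCO3, CH2Cl2, 0 → 23 °C
Reagents that add atoms: none
Why: Dess–Martin oxidation under bicarbonate buffering converts the neopentyl alcohol into the non-enolisable aldehyde quickly and without acid or base, before the alcohol can add to the cis-disposed oxirane.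

**Compound list**

1 | 2-(2-bromoethyl)-1,3-dioxolane | BrCCC1OCCO1 | starting material
2 | propyne | CC#C | starting material
3 | oxirane | C1CO1 | starting material
4 | [2-(1,3-dioxolan-2-yl)ethyl]magnesium bromide | Br[Mg]CCC1OCCO1 | intermediate (not isolated)
5 | [(1Z)-4-(1,3-dioxolan-2-yl)-2-methylbut-1-en-1-yl]copper | [Cu]/C=C(/C)CCC1OCCO1 | intermediate (not isolated)
6 | (3Z)-6-(1,3-dioxolan-2-yl)-4-methylhex-3-en-1-ol | OCC/C=C(/C)CCC1OCCO1 | intermediate
7 | 2-[(3Z)-6-bromo-3-methylhex-3-en-1-yl]-1,3-dioxolane | BrCC/C=C(/C)CCC1OCCO1 | intermediate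
8 | [(3Z)-6-(1,3-dioxolan-2-yl)-4-methylhex-3-en-1-yl]magnesium bromide | Br[Mg]CC/C=C(/C)CCC1OCCO1 | intermediate (not isolated)
9 | [(1Z,5Z)-8-(1,3-dioxolan-2-yl)-2,6-dimethylocta-1,5-dien-1-yl]copper | [Cu]/C=C(/C)CC/C=C(/C)CCC1OCCO1 | intermediate (not isolated)
10 | (3Z,7Z)-10-(1,3-dioxolan-2-yl)-4,8-dimethyldeca-3,7-dien-1-ol | OCC/C=C(/C)CC/C=C(/C)CCC1OCCO1 | intermediate
11 | (3Z,7Z)-10-(1,3-dioxolan-2-yl)-4,8-dimethyldeca-3,7-dienal | O=CC/C=C(/C)CC/C=C(/C)CCC1OCCO1 | intermediate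
12 | methyl 2-[bis(2,2,2-trifluoroethoxy)phosphoryl]acetate | COC(=O)CP(=O)(OCC(F)(F)F)OCC(F)(F)F | starting material
13 | 5-bromo-2-methylpent-2-ene | CC(C)=CCCBr | starting material
14 | methyl 2-[bis(2,2,2-trifluoroethoxy)phosphoryl]-6-methylhept-5-enoate (racemic) | COC(=O)C(CCC=C(C)C)P(=O)(OCC(F)(F)F)OCC(F)(F)F | intermediate
15 | methyl (2Z,5Z,9Z)-12-(1,3-dioxolan-2-yl)-6,10-dimethyl-2-(4-methylpent-3-en-1-yl)dodeca-2,5,9-trienoate | COC(=O)/C(CCC=C(C)C)=C\C/C=C(/C)CC/C=C(/C)CCC1OCCO1 | intermediate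
16 | methyl (2Z,5Z,9Z)-6,10-dimethyl-2-(4-methylpent-3-en-1-yl)-13-oxotrideca-2,5,9-trienoate | COC(=O)/C(CCC=C(C)C)=C\C/C=C(/C)CC/C=C(/C)CCC=O | intermediate
17 | 1-(triphenyl-λ5-phosphanylidene)propan-2-one | CC(=O)C=P(c1ccccc1)(c1ccccc1)c1ccccc1 | starting material
18 | methyl (2Z,5Z,9Z,13E)-6,10-dimethyl-2-(4-methylpent-3-en-1-yl)-15-oxohexadeca-2,5,9,13-tetraenoate | COC(=O)/C(CCC=C(C)C)=C\C/C=C(/C)CC/C=C(/C)CC/C=C/C(C)=O | intermediate
19 | methyl (2Z,5Z,9Z,13E)-6,10-dimethyl-2-(4-methylpent-3-en-1-yl)-15-{[tri(propan-2-yl)silyl]oxy}hexadeca-2,5,9,13,15-pentaenoate | COC(=O)/C(CCC=C(C)C)=C\C/C=C(/C)CC/C=C(/C)CC/C=C/C(=C)O[Si](C(C)C)(C(C)C)C(C)C | intermediate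
20 | (2Z,5Z,9Z,13E)-6,10-dimethyl-2-(4-methylpent-3-en-1-yl)-15-{[tri(propan-2-yl)silyl]oxy}hexadeca-2,5,9,13,15-pentaen-1-ol | OC/C(CCC=C(C)C)=C\C/C=C(/C)CC/C=C(/C)CC/C=C/C(=C)O[Si](C(C)C)(C(C)C)C(C)C | intermediate
21 | (2Z,5Z,9Z,13E)-6,10-dimethyl-2-(4-methylpent-3-en-1-yl)-15-{[tri(propan-2-yl)silyl]oxy}hexadeca-2,5,9,13,15-pentaenal | O=C/C(CCC=C(C)C)=C\C/C=C(/C)CC/C=C(/C)CC/C=C/C(=C)O[Si](C(C)C)(C(C)C)C(C)C | intermediate
22 | (1S,3Z,7Z,11S,15S)-4,8-dimethyl-15-(4-methylpent-3-en-1-yl)-13-{[tri(propan-2-yl)silyl]oxy}bicyclo[9.3.1]pentadeca-3,7,12-triene-15-carbaldehyde | CC(C)=CCC[C@]1(C=O)[C@H]2C/C=C(/C)CC/C=C(/C)CC[C@H]1C=C(O[Si](C(C)C)(C(C)C)C(C)C)C2 | intermediate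
23 | [(1S,3Z,7Z,11S,15S)-4,8-dimethyl-15-(4-methylpent-3-en-1-yl)-13-{[tri(propan-2-yl)silyl]oxy}bicyclo[9.3.1]pentadeca-3,7,12-trien-15-yl]methanol | CC(C)=CCC[C@]1(CO)[C@H]2C/C=C(/C)CC/C=C(/C)CC[C@H]1C=C(O[Si](C(C)C)(C(C)C)C(C)C)C2 | intermediate
24 | {[(1S,3Z,7Z,11S,15S)-15-{[(4-methoxyphenyl)methoxy]methyl}-4,8-dimethyl-15-(4-methylpent-3-en-1-yl)bicyclo[9.3.1]pentadeca-3,7,12-trien-13-yl]oxy}tri(propan-2-yl)silane | CC(C)=CCC[C@]1(COCc3ccc(OC)cc3)[C@H]2C/C=C(/C)CC/C=C(/C)CC[C@H]1C=C(O[Si](C(C)C)(C(C)C)C(C)C)C2 | intermediate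
25 | (1S,3Z,7Z,11S,15S)-15-{[(4-methoxyphenyl)methoxy]methyl}-4,8-dimethyl-15-(4-methylpent-3-en-1-yl)bicyclo[9.3.1]pentadeca-3,7,12-trien-13-yl trifluoromethanesulfonate | CC(C)=CCC[C@]1(COCc3ccc(OC)cc3)[C@H]2C/C=C(/C)CC/C=C(/C)CC[C@H]1C=C(OS(=O)(=O)C(F)(F)F)C2 | intermediate
26 | 4-[(1S,3Z,7Z,11R,15S)-15-{[(4-methoxyphenyl)methoxy]methyl}-4,8-dimethyl-15-(4-methylpent-3-en-1-yl)bicyclo[9.3.1]pentadeca-3,7,12-trien-12-yl]morpholine | CC(C)=CCC[C@]1(COCc3ccc(OC)cc3)[C@H]2C/C=C(/C)CC/C=C(/C)CC[C@H]1C(N4CCOCC4)=CC2 | intermediate (not isolated)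
27 | (1R,3Z,7Z,11R,15S)-15-{[(4-methoxyphenyl)methoxy]methyl}-4,8-dimethyl-15-(4-methylpent-3-en-1-yl)bicyclo[9.3.1]pentadeca-3,7-dien-12-one | CC(C)=CCC[C@]1(COCc3ccc(OC)cc3)[C@H]2C/C=C(/C)CC/C=C(/C)CC[C@H]1C(=O)CC2 | intermediate
28 | (1R,3Z,7Z,11R,12S,15S)-15-{[(4-methoxyphenyl)methoxy]methyl}-4,8-dimethyl-15-(4-methylpent-3-en-1-yl)spiro[bicyclo[9.3.1]pentadeca-3,7-diene-12,2'-oxirane] | CC(C)=CCC[C@]1(COCc3ccc(OC)cc3)[C@H]2C/C=C(/C)CC/C=C(/C)CC[C@H]1[C@@]1(CC2)CO1 | intermediate
29 | [(1R,3Z,7Z,11R,12S,15S)-4,8-dimethyl-15-(4-methylpent-3-en-1-yl)spiro[bicyclo[9.3.1]pentadeca-3,7-diene-12,2'-oxiran]-15-yl]methanol | CC(C)=CCC[C@]1(CO)[C@H]2C/C=C(/C)CC/C=C(/C)CC[C@H]1[C@@]1(CC2)CO1 | intermediate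
30 | (1R,3Z,7Z,11R,12S,15S)-4,8-dimethyl-15-(4-methylpent-3-en-1-yl)spiro[bicyclo[9.3.1]pentadeca-3,7-diene-12,2'-oxirane]-15-carbaldehyde | CC(C)=CCC[C@]1(C=O)[C@H]2C/C=C(/C)CC/C=C(/C)CC[C@H]1[C@@]1(CC2)CO1 | target

**Step count and risks**

Total step count: 19. Longest linear sequence: 18 (steps 1–4 and 6–19 from compound 1); step 5 is a one-step side branch.

The three steps most likely to fail:

Step 12 (macrobicyclisation). The strongly acidic boron catalyst may isomerise the Z-enal or protodesilylate the dienol ether faster than the slow 12-membered ring closure, and discrimination between the enal faces may be weaker for a β-substituted enal than for simple 2-substituted acroleins. Fallback, setting out from 21 and returning at 23: catalyst control is given up. 21 is cyclised without any Lewis acid (toluene, BHT, 140 °C, 1 mM, thermal intramolecular Diels–Alder) to racemic adduct, that is 22 together with its mirror image ent-22 F1. NaBH4 reduction as in step 13 gives 23 together with ent-23 F2. Esterification with (S)-O-acetylmandelic acid (DCC, DMAP, CH2Cl2) gives the diastereomeric esters, the O-acetylmandelate of 23 F3 and the O-acetylmandelate of ent-23 F4, which should be separable by chromatography. K2CO3 in MeOH cleaves F3 to enantiopure 23, which re-enters at step 14.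

Step 16 (1,2-carbonyl transposition). Norbornene-relayed palladation of C12–H, next to the fully substituted C11/C15 region, may be slower than direct ipso reduction of the alkenylpalladium species or Heck-type insertion into a ring alkene. Fallback, setting out from 24 and returning at 27: 24 is hydroxylated at C12 with 2-(phenylsulfonyl)-3-phenyloxaziridine (CHCl3, 60 °C), which does not epoxidise isolated alkenes, and desilylated (Bu4NF, AcOH) to the α-hydroxy ketone F5. Condensation with TsNHNH2 (EtOH) gives the tosylhydrazone F6. Catecholborane followed by NaOAc·3H2O reduces C13 to CH2 and gives the C12 alcohol F7. Dess–Martin oxidation of F7 gives 27.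

Step 17 (methylene transfer). Facial selectivity may be poor or inverted because both chair forms of the cyclohexanone can be populated and each has one axial C15 substituent. Fallback, setting out from 27 and returning at 29: the carbon is delivered from the C15 oxymethyl group, which lies on the required face. DDQ removes the ether to give the keto alcohol F8. BrCH2SiMe2Cl and imidazole give the (bromomethyl)dimethylsilyl ether F9. SmI2 (THF, −78 → 0 °C, intramolecular Barbier addition) closes the cyclic siloxane F10, with the new C–C bond necessarily cis to the tether. Tamao–Fleming oxidation (H2O2, KF, KHCO3, THF–MeOH) gives the triol F11. TsCl with Bu2SnO (cat.) and Et3N sulfonylates the primary hydroxyl of the 1,2-diol to the monotosylate F12, and K2CO3 in MeOH closes the oxirane to 29, which re-enters at step 19.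

Further compounds
F1 | step 12 | (1R,3Z,7Z,11R,15R)-4,8-dimethyl-15-(4-methylpent-3-en-1-yl)-13-{[tri(propan-2-yl)silyl]oxy}bicyclo[9.3.1]pentadeca-3,7,12-triene-15-carbaldehyde (ent-22) | CC(C)=CCC[C@@]1(C=O)[C@@H]2C/C=C(/C)CC/C=C(/C)CC[C@@H]1C=C(O[Si](C(C)C)(C(C)C)C(C)C)C2
F2 | step 12 | [(1R,3Z,7Z,11R,15R)-4,8-dimethyl-15-(4-methylpent-3-en-1-yl)-13-{[tri(propan-2-yl)silyl]oxy}bicyclo[9.3.1]pentadeca-3,7,12-trien-15-yl]methanol (ent-23) | CC(C)=CCC[C@@]1(CO)[C@@H]2C/C=C(/C)CC/C=C(/C)CC[C@@H]1C=C(O[Si](C(C)C)(C(C)C)C(C)C)C2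
F3 | step 12 | (2S)-2-acetoxy-2-phenylacetate of 23 | CC(C)=CCC[C@]1(COC(=O)[C@@H](OC(C)=O)c3ccccc3)[C@H]2C/C=C(/C)CC/C=C(/C)CC[C@H]1C=C(O[Si](C(C)C)(C(C)C)C(C)C)C2
F4 | step 12 | (2S)-2-acetoxy-2-phenylacetate of ent-23 | CC(C)=CCC[C@@]1(COC(=O)[C@@H](OC(C)=O)c3ccccc3)[C@@H]2C/C=C(/C)CC/C=C(/C)CC[C@@H]1C=C(O[Si](C(C)C)(C(C)C)C(C)C)C2
F5 | step 16 | (1S,3Z,7Z,11R,15S)-12-hydroxy-15-{[(4-methoxyphenyl)methoxy]methyl}-4,8-dimethyl-15-(4-methylpent-3-en-1-yl)bicyclo[9.3.1]pentadeca-3,7-dien-13-one (either C12 epimer) | CC(C)=CCC[C@]1(COCc3ccc(OC)cc3)[C@H]2C/C=C(/C)CC/C=C(/C)CC[C@H]1C(O)C(=O)C2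
F6 | step 16 | 4-methylbenzenesulfonohydrazone of F5 | CC(C)=CCC[C@]1(COCc3ccc(OC)cc3)[C@H]2C/C=C(/C)CC/C=C(/C)CC[C@H]1C(O)C(=NNS(=O)(=O)c3ccc(C)cc3)C2
F7 | step 16 | (1R,3Z,7Z,11R,15S)-15-{[(4-methoxyphenyl)methoxy]methyl}-4,8-dimethyl-15-(4-methylpent-3-en-1-yl)bicyclo[9.3.1]pentadeca-3,7-dien-12-ol (either C12 epimer) | CC(C)=CCC[C@]1(COCc3ccc(OC)cc3)[C@H]2C/C=C(/C)CC/C=C(/C)CC[C@H]1C(O)CC2
F8 | step 17 | (1R,3Z,7Z,11R,15S)-15-(hydroxymethyl)-4,8-dimethyl-15-(4-methylpent-3-en-1-yl)bicyclo[9.3.1]pentadeca-3,7-dien-12-one | CC(C)=CCC[C@]1(CO)[C@H]2C/C=C(/C)CC/C=C(/C)CC[C@H]1C(=O)CC2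
F9 | step 17 | (bromomethyl)dimethylsilyl ether of F8 | CC(C)=CCC[C@]1(CO[Si](C)(C)CBr)[C@H]2C/C=C(/C)CC/C=C(/C)CC[C@H]1C(=O)CC2
F10 | step 17 | cyclic dimethylsiloxane bridging the C15 oxymethyl group and the new C12 methylene, with a C12 tertiary alcohol | CC(C)=CCC[C@]1(CO[Si](C)(C)C3)[C@H]2C/C=C(/C)CC/C=C(/C)CC[C@H]1[C@@]3(O)CC2
F11 | step 17 | (1R,3Z,7Z,11R,12S,15S)-12,15-bis(hydroxymethyl)-4,8-dimethyl-15-(4-methylpent-3-en-1-yl)bicyclo[9.3.1]pentadeca-3,7-dien-12-ol | CC(C)=CCC[C@]1(CO)[C@H]2C/C=C(/C)CC/C=C(/C)CC[C@H]1[C@@](CO)(O)CC2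
F12 | step 17 | mono-4-methylbenzenesulfonate of F11 at the C12 hydroxymethyl group | CC(C)=CCC[C@]1(CO)[C@H]2C/C=C(/C)CC/C=C(/C)CC[C@H]1[C@@](COS(=O)(=O)c3ccc(C)cc3)(O)CC2
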